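**Plan**
- Retrosynthesis: cut the upper interflavan bond C4(top)–C8(middle) (flavan-4-yl cation plus arene). Then cut, in one event, the lower interflavan bond C4(middle)–C8(bottom) together with C2–C3 of the middle pyran ring C. This leads back to a 2-aryl-2,3-dihydrobenzofuran-3-carbaldehyde, and that to a (2R)-flavanone.
- Enabling feature: C4 of the middle unit sits on phloroglucinol ring A, ortho to O1 and O5 and para to O7, so a cation there is strongly stabilised. C2 is benzylic and carries O1, so it migrates easily. C2 can therefore shift from C4 onto a formyl carbon, which becomes C3.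
- Forward order: chromone → (2R)-flavanone → oxidative ring contraction to the trans dihydrobenzofuran ester → aldehyde → ring expansion with arylation by benzylated epiafzelechin (middle ring C and lower bond) → coupling with a C4-activated, C8-bromo-capped epiafzelechin (upper bond) → hydrogenolysis.
- Stereochemistry: top and bottom units come from (−)-epiafzelechin. Middle C2 comes from the ligand-controlled conjugate addition and is carried with retention through both 1,2-shifts. Middle C3 comes from the rotamer of the Lewis-acid-bound formyl group. Both C4 centres come from arene attack anti to the 3-oxygen (3,4-trans).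

Key step: step 8

Assumption: (−)-epiafzelechin 1, acetophenone 5 and boronic acid 8 are taken as purchasable; the target is read as epiafzelechin-(4β→8)-ent-epiafzelechin-(4α→8)-epiafzelechin, so only the ent-configured middle unit is built de novo.

**Step 1**
Reactants: 1 (−)-epiafzelechin
Product: 2 3,5,7,4'-tetra-O-benzyl-(−)-epiafzelechin
Conditions: BnBr (4.5 equiv), NaH (4.5 equiv), DMF, −40 °C to rt
Reagents that add atoms: benzyl bromide BrCc1ccccc1
Why: Williamson etherification of the three phenols and the secondary alcohol touches no stereocentre, and the cold start lets the 4'-phenoxide be benzylated before it can open ring C through a quinone methide.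

**Step 2**
Reactants: 2 3,5,7,4'-tetra-O-benzyl-(−)-epiafzelechin
Product: 3 8-bromo-3,5,7,4'-tetra-O-benzyl-(−)-epiafzelechin
Conditions: NBS (1.0 equiv), CH2Cl2, −78 °C to rt
Reagents that add atoms: N-bromosuccinimide O=C1CCC(=O)N1Br
Why: Electrophilic aromatic bromination of the phloroglucinol-type ring A should go to C8, the more accessible free position, and the bromine later blocks this site against self-condensation.

**Step 3**
Reactants: 3 8-bromo-3,5,7,4'-tetra-O-benzyl-(−)-epiafzelechin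
Product: 4 8-bromo-3,5,7,4'-tetra-O-benzyl-4β-(2-ethoxyethoxy)epiafzelechin (4-alkoxy trans to 3-benzyloxy)
Conditions: DDQ (2 equiv), 2-ethoxyethanol (5 equiv), CH2Cl2, rt
Reagents that add atoms: 2-ethoxyethanol CCOCCO
Why: Benzylic oxidation by DDQ (hydride abstraction at C4, helped by the ortho and para oxygens of ring A) and capture of the cation by the alcohol anti to the 3-benzyloxy group should give the 3,4-trans ether, a known way to activate C4 of benzylated flavan-3-ols.

**Step 4**
Reactants: 5 1-[2,4-bis(benzyloxy)-6-hydroxyphenyl]ethanone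
Product: 7 5,7-bis(benzyloxy)-4H-chromen-4-one, via enaminone 6 (not isolated)
Conditions: Me2NCH(OMe)2, toluene, 95 °C; then conc. HCl, CH2Cl2, 40 °C
Reagents that add atoms: N,N-dimethylformamide dimethyl acetal COC(OC)N(C)C
Why: Enaminone formation at the acetyl methyl group and acid-promoted cyclisation with loss of dimethylamine is the standard chromone synthesis from 2-hydroxyacetophenones.

**Step 5**
Reactants: 7 5,7-bis(benzyloxy)-4H-chromen-4-one; 8 4-(benzyloxy)phenylboronic acid
Product: 9 (2R)-5,7-bis(benzyloxy)-2-[4-(benzyloxy)phenyl]chroman-4-one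
Conditions: Pd(OCOCF3)2 (5 mol %), t-BuPyOx (6 mol %, the enantiomer that gives the 2R product), NH4PF6, H2O, ClCH2CH2Cl, 60 °C
Reagents that add atoms: none
Why: Palladium-catalysed asymmetric conjugate addition of an arylboronic acid to a chromone (aryl–palladium insertion, then protonation of the enolate) is a known reaction type, and the pyridine–oxazoline ligand fixes the face of attack at C2 and so sets the one stereocentre of the middle unit that is carried through.

**Step 6**
Reactants: 9 (2R)-5,7-bis(benzyloxy)-2-[4-(benzyloxy)phenyl]chroman-4-one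
Product: 10 methyl (2R,3R)-4,6-bis(benzyloxy)-2-[4-(benzyloxy)phenyl]-2,3-dihydrobenzofuran-3-carboxylate (2,3-trans)
Conditions: PhI(OAc)2 (1.2 equiv), H2SO4 (cat.), HC(OMe)3/MeOH, rt
Reagents that add atoms: trimethyl orthoformate COC(OC)OC
Why: Oxidative ring contraction of a flavanone with a trivalent iodine reagent: the enol ether is attacked at C3 anti to the 2-aryl group, and a 1,2-shift of electron-rich ring A from C4 to C3 with loss of iodobenzene should give the trans ester, with C2 untouched and C3 set by the anti course of the shift.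

**Step 7**
Reactants: 10 methyl (2R,3R)-4,6-bis(benzyloxy)-2-[4-(benzyloxy)phenyl]-2,3-dihydrobenzofuran-3-carboxylate
Product: 11 (2R,3R)-4,6-bis(benzyloxy)-2-[4-(benzyloxy)phenyl]-2,3-dihydrobenzofuran-3-carbaldehyde (2,3-trans)
Conditions: i-Bu2AlH (1.1 equiv), CH2Cl2, −78 °C; MeOH, aq. potassium sodium tartrate
Reagents that add atoms: none
Why: Partial reduction of the ester by i-Bu2AlH at −78 °C should stop at the aluminium hemiacetal, which gives the aldehyde on work-up; trans is the more stable arrangement, so any epimerisation at C3 converges on 11, which is used crude to avoid β-elimination of the phenoxide.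

**Step 8**
Reactants: 11 (2R,3R)-4,6-bis(benzyloxy)-2-[4-(benzyloxy)phenyl]-2,3-dihydrobenzofuran-3-carbaldehyde; 2 3,5,7,4'-tetra-O-benzyl-(−)-epiafzelechin (3 equiv)
Product: 13 5,7,4'-tri-O-benzyl-ent-epiafzelechin-(4α→8)-3,5,7,4'-tetra-O-benzylepiafzelechin, via ring-expanded flavan-4-yl cation 12 (not isolated)
Conditions: BF3·OEt2 (1.0 equiv), CH2Cl2, 4 Å MS, −78 to −30 °C; aq. NaHCO3
Reagents that add atoms: none
Why: Proposed new method: BF3 (passed from its etherate to the formyl oxygen of 11) activates the aldehyde, the benzylic O1-bearing C2 shifts suprafacially from the ring carbon (future C4) to the formyl carbon (future C3) to form the C2–C3 bond and leave the 2,4,6-trioxygenated benzyl cation 12 as its alkoxytrifluoroborate, and C8 of 2 captures this cation in a Friedel–Crafts alkylation, the proton lost from the arenium ion passing to the borate oxygen so that BF3 is released and the free 3-hydroxyl of 13 remains; the closest known reaction types are the acid-catalysed aldehyde–ketone rearrangement (1,2-shift to an activated formyl carbon, here the reverse of a semipinacol ring contraction) and the Lewis-acid coupling of flavan-4-yl cations with benzylated flavan-3-ols. Ring C of the middle unit is closed by a ring-expanding 1,2-alkyl shift (five- to six-membered, bridged three-centre transition state), and no other ring is formed. C2 keeps its configuration because the migrating carbon moves with retention. C3 is set by the rotamer of the formyl group: with the BF3-bound oxygen turned away from O1 and the fused arene, the trans aldehyde should give the 2,3-cis alkoxide. C4 is set by arene attack anti to the pseudo-axial 3-oxygen of 12 (3,4-trans), as in known couplings of 2,3-cis flavan-4-yl cations. The step needs the intramolecular shift to outrun direct addition of the arene to the activated formyl group and a hydride shift in 12 to the flavan-3-one; the cation-stabilising ring A, the low temperature and the excess of 2 should secure this, and C8 over C6 attack on 2 follows the usual preference of benzylated flavan-3-ols.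

**Step 9**
Reactants: 4 8-bromo-3,5,7,4'-tetra-O-benzyl-4β-(2-ethoxyethoxy)epiafzelechin; 13 5,7,4'-tri-O-benzyl-ent-epiafzelechin-(4α→8)-3,5,7,4'-tetra-O-benzylepiafzelechin (1.2 equiv)
Product: 15 8-bromo-3,5,7,4'-tetra-O-benzylepiafzelechin-(4β→8)-5,7,4'-tri-O-benzyl-ent-epiafzelechin-(4α→8)-3,5,7,4'-tetra-O-benzylepiafzelechin, via flavan-4-yl cation triflate 14 (not isolated)
Conditions: Me3SiOTf (0.2 equiv), CH2Cl2, −78 °C; Et3N quench
Reagents that add atoms: none
Why: Lewis-acid ionisation of the 4-ether gives cation 14, which should alkylate the most nucleophilic free position of 13, C8 of the ent unit, in the Friedel–Crafts coupling known for benzylated proanthocyanidin building blocks; attack anti to the 3-benzyloxy group sets the 4β (3,4-trans) bond and the C8 bromine of 4 prevents self-condensation.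

**Step 10**
Reactants: 15 protected trimer
Product: 16 epiafzelechin-(4β→8)-ent-epiafzelechin-(4α→8)-epiafzelechin (target)
Conditions: H2 (1 atm), Pd(OH)2/C, Et3N, THF/MeOH/H2O, rt
Reagents that add atoms: none
Why: Hydrogenolysis over Pd(OH)2/C should cleave all eleven benzyl ethers and the aryl C–Br bond without touching the stereocentres or the interflavan bonds, the amine taking up the HBr.

**Compound list**
1 | (−)-epiafzelechin, (2R,3R)-2-(4-hydroxyphenyl)chromane-3,5,7-triol | Oc1cc(O)c2c(c1)O[C@H](c1ccc(O)cc1)[C@H](O)C2 | starting material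
2 | 3,5,7,4'-tetra-O-benzyl-(−)-epiafzelechin | O(Cc1ccccc1)c1cc(OCc2ccccc2)c2c(c1)O[C@H](c1ccc(OCc3ccccc3)cc1)[C@H](OCc1ccccc1)C2 | intermediate
3 | 8-bromo-3,5,7,4'-tetra-O-benzyl-(−)-epiafzelechin | O(Cc1ccccc1)c1cc(OCc2ccccc2)c2c(c1Br)O[C@H](c1ccc(OCc3ccccc3)cc1)[C@H](OCc1ccccc1)C2 | intermediate
4 | 8-bromo-3,5,7,4'-tetra-O-benzyl-4β-(2-ethoxyethoxy)epiafzelechin | O(Cc1ccccc1)c1cc(OCc2ccccc2)c2c(c1Br)O[C@H](c1ccc(OCc3ccccc3)cc1)[C@H](OCc1ccccc1)[C@H]2OCCOCC | intermediate
5 | 1-[2,4-bis(benzyloxy)-6-hydroxyphenyl]ethanone | CC(=O)c1c(O)cc(OCc2ccccc2)cc1OCc1ccccc1 | starting material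
6 | (E)-1-[2,4-bis(benzyloxy)-6-hydroxyphenyl]-3-(dimethylamino)prop-2-en-1-one | CN(C)/C=C/C(=O)c1c(O)cc(OCc2ccccc2)cc1OCc1ccccc1 | intermediate
7 | 5,7-bis(benzyloxy)-4H-chromen-4-one | O=c1ccoc2cc(OCc3ccccc3)cc(OCc3ccccc3)c12 | intermediate
8 | 4-(benzyloxy)phenylboronic acid | OB(O)c1ccc(OCc2ccccc2)cc1 | starting material
9 | (2R)-5,7-bis(benzyloxy)-2-[4-(benzyloxy)phenyl]chroman-4-one | O(Cc1ccccc1)c1cc(OCc2ccccc2)c2c(c1)O[C@@H](c1ccc(OCc3ccccc3)cc1)CC2=O | intermediate
10 | methyl (2R,3R)-4,6-bis(benzyloxy)-2-[4-(benzyloxy)phenyl]-2,3-dihydrobenzofuran-3-carboxylate | O(Cc1ccccc1)c1cc(OCc2ccccc2)c2c(c1)O[C@@H](c1ccc(OCc3ccccc3)cc1)[C@@H]2C(=O)OC | intermediate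
11 | (2R,3R)-4,6-bis(benzyloxy)-2-[4-(benzyloxy)phenyl]-2,3-dihydrobenzofuran-3-carbaldehyde | O(Cc1ccccc1)c1cc(OCc2ccccc2)c2c(c1)O[C@@H](c1ccc(OCc3ccccc3)cc1)[C@@H]2C=O | intermediate
12 | (2S,3S)-5,7-bis(benzyloxy)-2-[4-(benzyloxy)phenyl]-3-(trifluoroboranuidyloxy)chroman-4-ylium (2,3-cis zwitterion) | O(Cc1ccccc1)c1cc(OCc2ccccc2)c2c(c1)O[C@@H](c1ccc(OCc3ccccc3)cc1)[C@@H](O[B-](F)(F)F)[CH+]2 | intermediate
13 | 5,7,4'-tri-O-benzyl-ent-epiafzelechin-(4α→8)-3,5,7,4'-tetra-O-benzylepiafzelechin | O(Cc1ccccc1)c1cc(OCc2ccccc2)c2c(c1)O[C@@H](c1ccc(OCc3ccccc3)cc1)[C@@H](O)[C@@H]2c1c(OCc2ccccc2)cc(OCc2ccccc2)c2c1O[C@H](c1ccc(OCc3ccccc3)cc1)[C@H](OCc1ccccc1)C2 | intermediate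
14 | 8-bromo-3,5,7,4'-tetra-O-benzylepiafzelechin-4-ylium triflate | O(Cc1ccccc1)c1cc(OCc2ccccc2)c2c(c1Br)O[C@H](c1ccc(OCc3ccccc3)cc1)[C@H](OCc1ccccc1)[CH+]2.[O-]S(=O)(=O)C(F)(F)F | intermediate
15 | 8-bromo-3,5,7,4'-tetra-O-benzylepiafzelechin-(4β→8)-5,7,4'-tri-O-benzyl-ent-epiafzelechin-(4α→8)-3,5,7,4'-tetra-O-benzylepiafzelechin | O(Cc1ccccc1)c1cc(OCc2ccccc2)c2c(c1Br)O[C@H](c1ccc(OCc3ccccc3)cc1)[C@H](OCc1ccccc1)[C@H]2c1c(OCc2ccccc2)cc(OCc2ccccc2)c2c1O[C@@H](c1ccc(OCc3ccccc3)cc1)[C@@H](O)[C@@H]2c1c(OCc2ccccc2)cc(OCc2ccccc2)c2c1O[C@H](c1ccc(OCc3ccccc3)cc1)[C@H](OCc1ccccc1)C2 | intermediate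
16 | epiafzelechin-(4β→8)-ent-epiafzelechin-(4α→8)-epiafzelechin | Oc1ccc([C@H]2Oc3cc(O)cc(O)c3[C@H](c3c(O)cc(O)c4c3O[C@@H](c3ccc(O)cc3)[C@@H](O)[C@@H]4c3c(O)cc(O)c4c3O[C@H](c3ccc(O)cc3)[C@H](O)C4)[C@H]2O)cc1 | target

**Totals**
Total steps: 10. Longest linear sequence: 7 steps (5 to 16, steps 4 to 10).

**Steps most likely to fail**

1. Step 8 (proposed new method). What may go wrong:
   - the arene may add directly to the activated formyl group before the shift;
   - the hydrogen on the ring carbon may shift to the formyl carbon in place of C2;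
   - the aldehyde may enolise and aromatise to a benzofuran;
   - the cation may undergo a hydride shift to the flavan-3-one;
   - the shift may occur through the other formyl rotamer, giving poor facial selectivity at C3, with C4 following it.

   Fallback, known chemistry only, from 9 back to 13. NaBH4 reduction gives the 2,4-cis alcohol (2R,4R)-5,7-bis(benzyloxy)-2-[4-(benzyloxy)phenyl]chroman-4-ol F1. MsCl/Et3N gives the mesylate (2R,4R)-5,7-bis(benzyloxy)-2-[4-(benzyloxy)phenyl]chroman-4-yl methanesulfonate F2, which is not isolated and eliminates in the same flask to (2R)-5,7-bis(benzyloxy)-2-[4-(benzyloxy)phenyl]-2H-chromene F3. Hydroboration–oxidation (BH3·THF, then NaOH/H2O2) anti to the 2-aryl group gives 5,7,4'-tri-O-benzyl-ent-afzelechin F4. Dess–Martin oxidation gives (2S)-5,7-bis(benzyloxy)-2-[4-(benzyloxy)phenyl]chroman-3-one F5. Reduction with LiBH(s-Bu)3 from the face opposite the aryl group gives 5,7,4'-tri-O-benzyl-ent-epiafzelechin F6. DDQ with 2-ethoxyethanol gives 5,7,4'-tri-O-benzyl-4α-(2-ethoxyethoxy)-ent-epiafzelechin F7. Me3SiOTf-catalysed coupling of F7 with an excess of 2 then gives 13.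

2. Step 6. What may go wrong: dehydrogenation to the flavone, a competing 2,3-shift of ring B to the isoflavone, or electrophilic attack of the iodine reagent on the electron-rich ring A.

   Fallback, from 9 back to 10, by a carbene-based ring contraction. Trifluoroacetylation of the lithium enolate (LiN(SiMe3)2, CF3CO2CH2CF3, −78 °C) gives the enol form of the 3-trifluoroacetyl ketone, (2S)-5,7-bis(benzyloxy)-2-[4-(benzyloxy)phenyl]-3-(2,2,2-trifluoro-1-hydroxyethylidene)chroman-4-one F8. C2 is spatially unchanged from 9 here and in the next compound; the descriptor changes only because C3 now outranks the aryl group. Deacylative diazo transfer (MsN3, Et3N) gives (2S)-5,7-bis(benzyloxy)-2-[4-(benzyloxy)phenyl]-3-diazochroman-4-one F9. Photochemical Wolff rearrangement in MeOH (ring A migrates, the ketene is trapped) should give 10 together with its 2,3-cis epimer, methyl (2R,3S)-4,6-bis(benzyloxy)-2-[4-(benzyloxy)phenyl]-2,3-dihydrobenzofuran-3-carboxylate F10. NaOMe/MeOH equilibrates the mixture to 10.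

3. Step 9. What may go wrong: alkylation at a C6 position instead of C8 of the ent unit, O-alkylation of the free 3-hydroxyl, or acid-induced cleavage and scrambling of the lower interflavan bond just made.

   Fallback, from 10 (with 4) back to 15, with the order of bond formation reversed. Me3SiOTf coupling of 4 with an excess of the benzofuran ester 10 at its C7 gives methyl (2R,3R)-4,6-bis(benzyloxy)-2-[4-(benzyloxy)phenyl]-7-[8-bromo-3,5,7,4'-tetra-O-benzylepiafzelechin-4β-yl]-2,3-dihydrobenzofuran-3-carboxylate F11. Reduction with i-Bu2AlH gives the corresponding aldehyde, (2R,3R)-4,6-bis(benzyloxy)-2-[4-(benzyloxy)phenyl]-7-[8-bromo-3,5,7,4'-tetra-O-benzylepiafzelechin-4β-yl]-2,3-dihydrobenzofuran-3-carbaldehyde F12. The ring expansion with arylation of step 8, run on F12 with 2, then gives 15.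

**Further compounds**
F1 | step 8 | (2R,4R)-5,7-bis(benzyloxy)-2-[4-(benzyloxy)phenyl]chroman-4-ol | O(Cc1ccccc1)c1cc(OCc2ccccc2)c2c(c1)O[C@@H](c1ccc(OCc3ccccc3)cc1)C[C@H]2O
F2 | step 8 | (2R,4R)-5,7-bis(benzyloxy)-2-[4-(benzyloxy)phenyl]chroman-4-yl methanesulfonate (not isolated) | O(Cc1ccccc1)c1cc(OCc2ccccc2)c2c(c1)O[C@@H](c1ccc(OCc3ccccc3)cc1)C[C@H]2OS(C)(=O)=O
F3 | step 8 | (2R)-5,7-bis(benzyloxy)-2-[4-(benzyloxy)phenyl]-2H-chromene | O(Cc1ccccc1)c1cc(OCc2ccccc2)c2c(c1)O[C@@H](c1ccc(OCc3ccccc3)cc1)C=C2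
F4 | step 8 | 5,7,4'-tri-O-benzyl-ent-afzelechin, (2S,3R) | O(Cc1ccccc1)c1cc(OCc2ccccc2)c2c(c1)O[C@@H](c1ccc(OCc3ccccc3)cc1)[C@H](O)C2
F5 | step 8 | (2S)-5,7-bis(benzyloxy)-2-[4-(benzyloxy)phenyl]chroman-3-one | O(Cc1ccccc1)c1cc(OCc2ccccc2)c2c(c1)O[C@@H](c1ccc(OCc3ccccc3)cc1)C(=O)C2
F6 | step 8 | 5,7,4'-tri-O-benzyl-ent-epiafzelechin, (2S,3S) | O(Cc1ccccc1)c1cc(OCc2ccccc2)c2c(c1)O[C@@H](c1ccc(OCc3ccccc3)cc1)[C@@H](O)C2
F7 | step 8 | 5,7,4'-tri-O-benzyl-4α-(2-ethoxyethoxy)-ent-epiafzelechin | O(Cc1ccccc1)c1cc(OCc2ccccc2)c2c(c1)O[C@@H](c1ccc(OCc3ccccc3)cc1)[C@@H](O)[C@@H]2OCCOCC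
F8 | step 6 | (2S)-5,7-bis(benzyloxy)-2-[4-(benzyloxy)phenyl]-3-(2,2,2-trifluoro-1-hydroxyethylidene)chroman-4-one (enol form of the 3-trifluoroacetyl ketone) | O(Cc1ccccc1)c1cc(OCc2ccccc2)c2c(c1)O[C@@H](c1ccc(OCc3ccccc3)cc1)C(C2=O)=C(O)C(F)(F)F
F9 | step 6 | (2S)-5,7-bis(benzyloxy)-2-[4-(benzyloxy)phenyl]-3-diazochroman-4-one | O(Cc1ccccc1)c1cc(OCc2ccccc2)c2c(c1)O[C@@H](c1ccc(OCc3ccccc3)cc1)C(=[N+]=[N-])C2=O
F10 | step 6 | methyl (2R,3S)-4,6-bis(benzyloxy)-2-[4-(benzyloxy)phenyl]-2,3-dihydrobenzofuran-3-carboxylate (2,3-cis) | O(Cc1ccccc1)c1cc(OCc2ccccc2)c2c(c1)O[C@@H](c1ccc(OCc3ccccc3)cc1)[C@H]2C(=O)OC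
F11 | step 9 | methyl (2R,3R)-4,6-bis(benzyloxy)-2-[4-(benzyloxy)phenyl]-7-[8-bromo-3,5,7,4'-tetra-O-benzylepiafzelechin-4β-yl]-2,3-dihydrobenzofuran-3-carboxylate | O(Cc1ccccc1)c1cc(OCc2ccccc2)c2c(c1Br)O[C@H](c1ccc(OCc3ccccc3)cc1)[C@H](OCc1ccccc1)[C@H]2c1c(OCc2ccccc2)cc(OCc2ccccc2)c2c1O[C@@H](c1ccc(OCc3ccccc3)cc1)[C@@H]2C(=O)OC
F12 | step 9 | (2R,3R)-4,6-bis(benzyloxy)-2-[4-(benzyloxy)phenyl]-7-[8-bromo-3,5,7,4'-tetra-O-benzylepiafzelechin-4β-yl]-2,3-dihydrobenzofuran-3-carbaldehyde | O(Cc1ccccc1)c1cc(OCc2ccccc2)c2c(c1Br)O[C@H](c1ccc(OCc3ccccc3)cc1)[C@H](OCc1ccccc1)[C@H]2c1c(OCc2ccccc2)cc(OCc2ccccc2)c2c1O[C@@H](c1ccc(OCc3ccccc3)cc1)[C@@H]2C=O
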